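**Retrosynthetic overview**
1. Labels. Ring A (cyclobutane) = C-a (spiro carbon), C-b (CH bearing propyl), C-c (fusion CH next to the ring CH2), C-d (fusion CH next to the butenolide α-carbon). Ring B (cyclohexene) = C-d, Cα, Cβ, C4, C5, C-c. Ring C is the butylidene-butenolide on Cα=Cβ and ring D is the spiro-phthalide at C-a.
2. Feature used. The four non-fusion carbons of ring B (Cα–Cβ–C4–C5) form a butadiene unit, and the fusion bond C-c–C-d lies β,α to C-a. Ring A with C-a as a ketone is therefore cyclobut-2-enone 3, and ring B is its Diels–Alder adduct with the 1-silyloxy-2-pentynyl diene 9 (oxygen on Cα, alkyne on Cβ).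
3. Ring C: (Z)-alkylidene butenolide ⇒ silver-catalysed 5-exo-dig closure of enynoic acid 26 ⇒ carbonylation of enol triflate 25 ⇒ conjugate reduction of 2-alkynyl enone 23 ⇒ the Cα–O bond of the adduct.
4. Ring D and C-a come from convex-face addition of an o-(methoxycarbonyl)aryl Grignard reagent to ketone 17. The concave propyl at C-b comes from propylidene enone 15, whose conjugate reduction forms the C-b enolate regiospecifically for convex protonation. Direct alkylation would give the convex epimer, and re-enolising that epimer would compete with C-d deprotonation and loss of the silyloxy group.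
5. Order of rings: A (bought with 1) → B (step 6) → D (step 10) → C (step 15). The arene is bought with 18.

Key step: step 6

Assumption: the sense of induction in step 6 is taken from the α-C–H···O binding model for s-trans cyclic enones on this catalyst family. The catalyst from (R)-α,α-diphenylprolinol would serve in the same way if the sense were reversed.

Convention: "convex/exo" is the face of ring A that carries the C-c and C-d hydrogens. "Concave/endo" is the side of ring B.

**Step 1**
Reactants: 1 3-oxocyclobutane-1-carboxylic acid
Product: 2 3-bromocyclobutan-1-one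
Conditions: HgO, Br2, CH2Cl2, reflux
Reagents that add atoms: bromine, BrBr
Why: Hunsdiecker-type radical bromodecarboxylation (HgO/Br2 variant) replaces CO2H by Br, the ketone is inert, and no stereocentre arises.

**Step 2**
Reactants: 2 3-bromocyclobutan-1-one
Product: 3 cyclobut-2-en-1-one
Conditions: n-Bu3N, neat, rt, product distilled under reduced pressure into a cold trap, kept as a cold CH2Cl2 solution
Reagents that add atoms: none
Why: E1cB dehydrobromination of a β-bromo ketone by a high-boiling, non-nucleophilic amine lets the volatile enone leave the flask before it can polymerise.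

**Step 3**
Reactants: 4 (E)-but-2-enal (crotonaldehyde)
Product: 6 (Z)-2-bromobut-2-enal, via 2,3-dibromobutanal 5 (not isolated)
Conditions: Br2, CH2Cl2, 0 °C; then Et3N, 0 °C → rt
Reagents that add atoms: bromine, BrBr
Why: Bromine addition to the alkene followed by base-induced loss of the acidic α-hydrogen and the β-bromide (bromination–dehydrobromination) should give the more stable bromoenal with methyl trans to CHO.

**Step 4**
Reactants: 6 (Z)-2-bromobut-2-enal; 7 pent-1-yne
Product: 8 (E)-2-(pent-1-yn-1-yl)but-2-enal
Conditions: PdCl2(PPh3)2 (3 mol%), CuI (5 mol%), Et3N, THF, 0 °C → rt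
Reagents that add atoms: none
Why: Sonogashira coupling, in which zerovalent palladium inserts into the activated C(sp2)–Br bond with retention of alkene geometry and the tertiary amine avoids conjugate addition to the enal.

**Step 5**
Reactants: 8 (E)-2-(pent-1-yn-1-yl)but-2-enal
Product: 9 (1Z)-1-(tert-butyldimethylsilyloxy)-2-(pent-1-yn-1-yl)buta-1,3-diene
Conditions: TBSOTf, Et3N, Et2O, 0 °C → rt
Reagents that add atoms: tert-butyldimethylsilyl triflate, CC(C)(C)[Si](C)(C)OS(=O)(=O)C(F)(F)F
Why: Silyl dienol ether formation by O-silylation and loss of a γ-proton from the s-trans enal places OTBS trans to the new vinyl group (1Z, next to the slim alkyne), the only geometry that can reach the reactive s-cis diene.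

**Step 6**
Reactants: 3 cyclobut-2-en-1-one; 9 (1Z)-1-(tert-butyldimethylsilyloxy)-2-(pent-1-yn-1-yl)buta-1,3-diene
Product: 10 (1R,2R,6S)-2-(tert-butyldimethylsilyloxy)-3-(pent-1-yn-1-yl)bicyclo[4.2.0]oct-3-en-8-one (cis-fused endo adduct; C1 = C-d, C2 = Cα, C6 = C-c, C7 = C-b, C8 = C-a)
Conditions: (S)-3,3-diphenyl-1-(2-methylphenyl)tetrahydro-1H,3H-pyrrolo[1,2-c][1,3,2]oxazaborole (12 mol%) + AlBr3 (10 mol%), CH2Cl2, −78 °C; pH 7 buffer
Reagents that add atoms: none
Why: The carbonyl oxygen of 3 binds to the boron of the AlBr3-activated oxazaborolidine, which lowers the enone LUMO, and the s-cis form of 9 adds in a concerted but asynchronous normal-demand [4+2] cycloaddition in which the bond from the unsubstituted diene terminus (C5) to the enone β-carbon (C-c) runs ahead of the bond from the silyloxy-bearing terminus (Cα) to the α-carbon (C-d). The closest known reactions are the Diels–Alder additions of cyclobutenone to 1-oxygenated dienes and the oxazaborolidinium-catalysed enantioselective Diels–Alder reactions of cyclic enones, cyclobutenones included. Ring B is closed by an intermolecular suprafacial [4π+2π] union that makes both σ-bonds in one step, while ring A is carried in intact. C-c and C-d come out cis because the ring-locked cis-alkene adds suprafacially, and Cα is set by the endo transition state (carbonyl under the diene) acting on the outward-pointing silyloxy group of the (1Z)-diene, which puts OTBS cis to C-a. The absolute sense comes from the catalyst: the enone should sit on the convex face of the bicycle, held by the B–O bond and an α-C–H···O contact, with one phenyl of the CPh2 group covering the Re face of the α-carbon, so that the diene reaches the Si face. The step needs ortho regiochemistry, secured by the 1-silyloxy donor that places the largest HOMO coefficient on C5 and outweighs the 2-alkynyl group, and it needs the diene to outlast the Lewis acid, secured by the strain-raised reactivity of 3 that allows −78 °C and by the robust TBS group.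

**Step 7**
Reactants: 10 Diels–Alder adduct; 11 propanal
Product: 13 (1R,2R,6S)-2-(tert-butyldimethylsilyloxy)-7-exo-(1-hydroxypropyl)-3-(pent-1-yn-1-yl)bicyclo[4.2.0]oct-3-en-8-one (carbinol epimers), via lithium enolate 12 (not isolated)
Conditions: LiN(i-Pr)2, THF, −78 °C; 11, −78 °C; AcOH quench at −78 °C
Reagents that add atoms: none
Why: Kinetic deprotonation takes the open C-b methylene rather than the ring-fusion C-d hydrogen, and aldol addition to propanal occurs on the convex face, so both new centres are temporary and are erased in steps 8 and 9.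

**Step 8**
Reactants: 13 aldol adduct
Product: 15 (7E)-2-(tert-butyldimethylsilyloxy)-3-(pent-1-yn-1-yl)-7-propylidenebicyclo[4.2.0]oct-3-en-8-one (C-c and C-d and Cα as in 10), via mesylate 14 (not isolated)
Conditions: MsCl, Et3N (excess), CH2Cl2, 0 °C → rt
Reagents that add atoms: none
Why: Aldol dehydration by mesylation and E1cB elimination, in which the side-chain mesylate leaves far faster than the silyloxy group β to the ketone, so a mild amine base suffices; the alkene geometry is of no consequence.

**Step 9**
Reactants: 15 propylidene enone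
Product: 17 (1R,2R,6S,7R)-2-(tert-butyldimethylsilyloxy)-3-(pent-1-yn-1-yl)-7-propylbicyclo[4.2.0]oct-3-en-8-one (propyl endo), via copper enolate 16 (not isolated)
Conditions: [(Ph3P)CuH]6, degassed toluene, H2O (few equiv), 0 °C → rt
Reagents that add atoms: none
Why: Copper hydride conjugate reduction of the s-cis exocyclic enone forms the C-a/C-b enolate regiospecifically, and water protonates C-b from the convex face, which pushes propyl to the concave side (kinetic protonation); the unactivated enyne should not react at this temperature.

**Step 10**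
Reactants: 17 endo-propyl ketone; 18 methyl 2-iodobenzoate
Product: 21 2-(tert-butyldimethylsilyloxy)-3-(pent-1-yn-1-yl)-7-propyl-3'H-spiro[bicyclo[4.2.0]oct-3-ene-8,1'-[2]benzofuran]-3'-one (aryl on the convex face; lactone O on the concave face; C-a R), via aryl Grignard reagent 19 (not isolated), via magnesium alkoxide 20 (not isolated)
Conditions: 18, i-PrMgCl·LiCl, THF, −40 °C; then 17 premixed with LaCl3·2LiCl, −40 °C → rt
Reagents that add atoms: none
Why: Iodine–magnesium exchange gives an ester-tolerant aryl Grignard reagent whose 1,2-addition to the strained ketone comes from the convex face, because only hydrogens stand there while ring B, propyl and OTBS block the other side. This sets C-a, and the alkoxide then closes onto the ortho ester (lactonisation) to give the phthalide.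

**Step 11**
Reactants: 21 silyl ether
Product: 22 2-hydroxy-3-(pent-1-yn-1-yl)-7-propyl-3'H-spiro[bicyclo[4.2.0]oct-3-ene-8,1'-[2]benzofuran]-3'-one (all centres as in 21)
Conditions: HF·pyridine, THF/pyridine, 0 °C → rt
Reagents that add atoms: none
Why: Fluoride-driven Si–O cleavage in a weakly acidic medium spares the lactone and the enyne and avoids a free alkoxide next to the phthalide.

**Step 12**
Reactants: 22 allylic alcohol
Product: 23 3-(pent-1-yn-1-yl)-7-propyl-3'H-spiro[bicyclo[4.2.0]oct-3-ene-8,1'-[2]benzofuran]-2,3'-dione (C-a to C-d unchanged)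
Conditions: Dess–Martin periodinane, CH2Cl2, 0 °C → rt
Reagents that add atoms: none
Why: Dess–Martin oxidation works without base, so the C-d hydrogen (now α to the ketone and β to the lactone oxygen) is not removed, and the cis 4/6 fusion is the preferred one in any case.

**Step 13**
Reactants: 23 2-alkynyl enone
Product: 25 enol triflate with Cα(OTf)=Cβ(pentynyl) and C4 now CH2 (C-a to C-d unchanged), via lithium enolate 24 (not isolated)
Conditions: LiBH(s-Bu)3 (1.05 equiv), THF, −78 °C; then N-(5-chloropyridin-2-yl)bis(trifluoromethanesulfonimide), −78 → 0 °C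
Reagents that add atoms: N-(5-chloropyridin-2-yl)bis(trifluoromethanesulfonimide), FC(F)(F)S(=O)(=O)N(c1ccc(Cl)cn1)S(=O)(=O)C(F)(F)F
Why: Conjugate reduction–enolate triflation, in which the bulky borohydride adds 1,4 at the unhindered C4 and the resulting Cα=Cβ enolate is trapped on oxygen, so the tetrasubstituted alkene is placed without enolising toward C-d.

**Step 14**
Reactants: 25 enol triflate
Product: 26 enynoic acid with Cα(CO2H)=Cβ(pentynyl) (C-a to C-d unchanged)
Conditions: Pd(OAc)2 (5 mol%), 1,3-bis(diphenylphosphino)propane (6 mol%), CO (1 atm), H2O, i-Pr2NEt, DMF, 50 °C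
Reagents that add atoms: carbon monoxide, [C-]#[O+]; water, O
Why: Palladium-catalysed hydroxycarbonylation of an enol triflate (oxidative addition, CO insertion, hydrolysis) installs the carboxyl carbon on Cα with the alkene position kept.

**Step 15**
Reactants: 26 enynoic acid
Product: 27 target CNP0248594.2 (C-a R, C-b R, C-c S, C-d R; Z-butylidene)
Conditions: AgNO3 (10 mol%), acetone, rt, dark
Reagents that add atoms: none
Why: Silver-catalysed 5-exo-dig lactonisation of a (Z)-2-en-4-ynoic acid, in which anti attack of the carboxyl oxygen on the silver-bound alkyne and protodemetalation leave propyl cis to the ring oxygen, giving the Z-alkylidene butenolide.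

**Compound list**
1 | 3-oxocyclobutane-1-carboxylic acid | O=C1CC(C(=O)O)C1 | starting material
2 | 3-bromocyclobutan-1-one | O=C1CC(Br)C1 | intermediate
3 | cyclobut-2-en-1-one | O=C1C=CC1 | intermediate
4 | (E)-but-2-enal | C/C=C/C=O | starting material
5 | 2,3-dibromobutanal | CC(Br)C(Br)C=O | intermediate
6 | (Z)-2-bromobut-2-enal | C/C=C(Br)/C=O | intermediate
7 | pent-1-yne | C#CCCC | starting material
8 | (E)-2-(pent-1-yn-1-yl)but-2-enal | C/C=C(C#CCCC)/C=O | intermediate
9 | (1Z)-1-(tert-butyldimethylsilyloxy)-2-(pent-1-yn-1-yl)buta-1,3-diene | C=C/C(C#CCCC)=C/O[Si](C)(C)C(C)(C)C | intermediate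
10 | (1R,2R,6S)-2-(tert-butyldimethylsilyloxy)-3-(pent-1-yn-1-yl)bicyclo[4.2.0]oct-3-en-8-one | O=C1C[C@@H]2CC=C(C#CCCC)[C@H](O[Si](C)(C)C(C)(C)C)[C@H]12 | intermediate
11 | propanal | CCC=O | starting material
12 | lithium enolate of 10 (C-a/C-b) | [Li+].[O-]C1=C[C@@H]2CC=C(C#CCCC)[C@H](O[Si](C)(C)C(C)(C)C)[C@H]12 | intermediate
13 | 7-exo-(1-hydroxypropyl) ketone (carbinol epimers) | O=C1[C@@H](C(O)CC)[C@@H]2CC=C(C#CCCC)[C@H](O[Si](C)(C)C(C)(C)C)[C@H]12 | intermediate
14 | mesylate of 13 | O=C1[C@@H](C(CC)OS(C)(=O)=O)[C@@H]2CC=C(C#CCCC)[C@H](O[Si](C)(C)C(C)(C)C)[C@H]12 | intermediate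
15 | (7E)-7-propylidene enone | O=C1/C(=C/CC)[C@@H]2CC=C(C#CCCC)[C@H](O[Si](C)(C)C(C)(C)C)[C@H]12 | intermediate
16 | copper enolate (C-a/C-b, propyl on C-b) | [Cu+].[O-]C1=C(CCC)[C@@H]2CC=C(C#CCCC)[C@H](O[Si](C)(C)C(C)(C)C)[C@H]12 | intermediate
17 | (1R,2R,6S,7R)-2-(tert-butyldimethylsilyloxy)-3-(pent-1-yn-1-yl)-7-propylbicyclo[4.2.0]oct-3-en-8-one | O=C1[C@H](CCC)[C@@H]2CC=C(C#CCCC)[C@H](O[Si](C)(C)C(C)(C)C)[C@H]12 | intermediate
18 | methyl 2-iodobenzoate | COC(=O)c1ccccc1I | starting material
19 | 2-(methoxycarbonyl)phenylmagnesium chloride | COC(=O)c1ccccc1[Mg]Cl | intermediate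
20 | magnesium alkoxide of the tertiary carbinol | CC(C)(C)[Si](C)(C)O[C@H]2C(C#CCCC)=CC[C@H]1[C@@H](CCC)[C@](O[Mg]Cl)(c3ccccc3C(=O)OC)[C@@H]21 | intermediate
21 | spiro-phthalide silyl ether | CC(C)(C)[Si](C)(C)O[C@H]2C(C#CCCC)=CC[C@H]1[C@@H](CCC)[C@@]3(OC(=O)c4ccccc43)[C@@H]21 | intermediate
22 | spiro-phthalide allylic alcohol | O[C@H]2C(C#CCCC)=CC[C@H]1[C@@H](CCC)[C@@]3(OC(=O)c4ccccc43)[C@@H]21 | intermediate
23 | spiro-phthalide 2-alkynyl enone | O=C2C(C#CCCC)=CC[C@H]1[C@@H](CCC)[C@@]3(OC(=O)c4ccccc43)[C@@H]21 | intermediate
24 | lithium enolate (Cα/Cβ) | [Li+].[O-]C2=C(C#CCCC)CC[C@H]1[C@@H](CCC)[C@@]3(OC(=O)c4ccccc43)[C@@H]21 | intermediate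
25 | enol triflate | FC(F)(F)S(=O)(=O)OC2=C(C#CCCC)CC[C@H]1[C@@H](CCC)[C@@]3(OC(=O)c4ccccc43)[C@@H]21 | intermediate
26 | enynoic acid | OC(=O)C2=C(C#CCCC)CC[C@H]1[C@@H](CCC)[C@@]3(OC(=O)c4ccccc43)[C@@H]21 | intermediate
27 | CNP0248594.2 | CCC/C=C1\OC(=O)C2=C1CC[C@H]1[C@@H](CCC)[C@@]3(OC(=O)c4ccccc43)[C@@H]21 | target

**Totals**
Total step count: 15. Longest linear sequence: 13 steps (steps 3–15, from crotonaldehyde). The cyclobutenone branch (steps 1–2) joins at step 6.

**Steps most likely to fail**

Step 6.
- What may go wrong: the Lewis acid may divert the silyl dienol ether into a stepwise Mukaiyama–Michael or [2+2] pathway or strip the silyl group. The small unsubstituted enone may also be held too loosely for good face discrimination.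
- Fallback: this sets out from 3 and 9. The two are combined without any catalyst in toluene at rt, where the ring strain of 3 alone should drive the endo, ortho-selective cycloaddition. This gives 10 together with its mirror-image adduct F1.
- The two are separated by preparative supercritical-fluid chromatography on an amylose tris(3,5-dimethylphenylcarbamate) phase. The route is rejoined at 10.

Step 9.
- What may go wrong: protonation in a wet medium at room temperature beside basic copper species may be followed by epimerisation at C-b to the more stable convex epimer. Slow hydrocupration of the enyne may also compete.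
- Fallback: this sets out from 10 and builds the same enolate by C–C bond formation at low temperature. Enolate 12 (LiN(i-Pr)2, THF, −78 °C) is treated with dimethyl(methylidene)ammonium iodide to give the Mannich base F2.
- MeI then gives the quaternary ammonium iodide F3, and aqueous NaHCO3/CH2Cl2 releases the α-methylene ketone F4.
- Et2CuLi in THF at −78 °C adds ethyl to the methylene carbon to give the lithium enolate F5. This is quenched at −78 °C with 2,6-di-tert-butyl-4-methylphenol, a bulky proton donor that can only reach the convex face. The route is rejoined at 17.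

Step 10.
- What may go wrong: the ester-bearing aryl Grignard reagent is a hindered, sluggish nucleophile. Enolisation of 17 (scrambling at C-b, or loss of silanolate after C-d deprotonation) and self-condensation of the reagent may outrun addition.
- Fallback: this sets out from 17. 2-Bromobenzyl alcohol and n-BuLi (2 equiv, THF, −78 °C) give the dilithio reagent F6, a far more reactive nucleophile without an ester.
- F6 adds to 17 at −78 °C from the convex face to give the diol F7.
- MnO2 in CH2Cl2 oxidises the benzylic alcohol, and the lactol F8 that forms is oxidised further in the same flask to the phthalide. The route is rejoined at 21.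

**Further compounds**
F1 | step 6 | (1S,2S,6R)-2-(tert-butyldimethylsilyloxy)-3-(pent-1-yn-1-yl)bicyclo[4.2.0]oct-3-en-8-one (enantiomer of 10) | O=C1C[C@H]2CC=C(C#CCCC)[C@@H](O[Si](C)(C)C(C)(C)C)[C@@H]12
F2 | step 9 | 7-exo-(dimethylaminomethyl) ketone (Mannich base of 10) | O=C1[C@@H](CN(C)C)[C@@H]2CC=C(C#CCCC)[C@H](O[Si](C)(C)C(C)(C)C)[C@H]12
F3 | step 9 | trimethylammoniomethyl ketone iodide | O=C1[C@@H](C[N+](C)(C)C)[C@@H]2CC=C(C#CCCC)[C@H](O[Si](C)(C)C(C)(C)C)[C@H]12.[I-]
F4 | step 9 | 7-methylidene ketone | O=C1C(=C)[C@@H]2CC=C(C#CCCC)[C@H](O[Si](C)(C)C(C)(C)C)[C@H]12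
F5 | step 9 | lithium enolate (C-a/C-b, propyl on C-b) | [Li+].[O-]C1=C(CCC)[C@@H]2CC=C(C#CCCC)[C@H](O[Si](C)(C)C(C)(C)C)[C@H]12
F6 | step 10 | lithium 2-lithiobenzyl oxide | [Li]OCc1ccccc1[Li]
F7 | step 10 | tertiary carbinol bearing a 2-(hydroxymethyl)phenyl group at C-a (diol) | CC(C)(C)[Si](C)(C)O[C@H]2C(C#CCCC)=CC[C@H]1[C@@H](CCC)[C@](O)(c3ccccc3CO)[C@@H]21
F8 | step 10 | spiro-lactol (anomers) | CC(C)(C)[Si](C)(C)O[C@H]2C(C#CCCC)=CC[C@H]1[C@@H](CCC)[C@@]3(OC(O)c4ccccc43)[C@@H]21
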